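**Plan**

Numbering: C1 quaternary methyl-bearing fusion carbon, C2 acetoxy carbon, C3 CH2, C4 isopropyl carbinol, C5 fusion CH, C6 anisoyloxy carbon, C7 CH2, C8(CH3)=C9, C10 CH2.
Retrosynthesis: the two ester C–O bonds are cut first, then C1–C5 and C1–C10. The seven-membered ring C5–C6–C7–C8–C9–C10–C1, with oxygen on C6 and methyl on C8, is a 2-methoxy-4-methylphenyl ring (C5 to C10) widened by the quaternary carbon C1, and C1 lies next to the C2 oxygen, so it is the carbene carbon of an α-methyl diazoketone. The last cuts are C1–C2 (acid chloride plus diazoethane) and C3–C4 (allylation of an aryl isopropyl ketone).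
Forward: the arene receives C4 and the C3–C2 chain first; step 8 then closes the cyclopentanone ring and enlarges the benzene ring to the seven-membered ring in one operation; the remaining steps adjust oxidation levels (C2, C6, diene to C8=C9) and attach the two esters.
Stereochemistry: C4 from a reagent-controlled, phenol-directed allylation; C1 from C4 in the Buchner step; C2 from an oxazaborolidine-controlled reduction; C5 from equilibrating protonation (trans ring fusion); C6 from hydride delivery by the C4 hydroxyl.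

Key step: step 8

Assumption: the (S,S)-enantiomer of allylsilane 5 is taken to deliver allyl to the ketone face that gives (R)-6; if this ketone class shows the opposite sense, the (R,R)-reagent is used with no other change.

**Route**

Step 1
Reactants: 1 3-methylphenol; 2 2-methylpropanoyl chloride
Product: 4 1-(2-hydroxy-4-methylphenyl)-2-methylpropan-1-one, via 3-methylphenyl 2-methylpropanoate 3 (not isolated)
Conditions: neat, 80 °C; then AlCl3 (1.5 equiv), 140 °C; aq. HCl work-up
Reagents that add atoms: none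
Why: O-acylation followed by a high-temperature Fries rearrangement should place the acyl group ortho to the phenol oxygen at the unhindered position para to methyl, where the aluminium chelate of the 2-hydroxyaryl ketone is the thermodynamic product.

Step 2
Reactants: 4 1-(2-hydroxy-4-methylphenyl)-2-methylpropan-1-one; 5 (3aS,7aS)-2-allyl-1,3-bis(4-bromobenzyl)-2-chlorooctahydro-1H-1,3,2-benzodiazasilole
Product: 6 2-[(3R)-3-hydroxy-2-methylhex-5-en-3-yl]-5-methylphenol
Conditions: 5 (1.5 equiv), CH2Cl2, 25–40 °C; then 1 M HCl, EtOAc, 0 °C (brief)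
Reagents that add atoms: none
Why: Phenol-directed enantioselective allylation of a ketone with a chiral strained allylchlorosilane: the phenol displaces chloride at silicon and the bound ketone is allylated intramolecularly through a closed chair transition state, a mode that tolerates hindered 2-hydroxyaryl ketones, so the diamine backbone should set C4 as R.

Step 3
Reactants: 6 2-[(3R)-3-hydroxy-2-methylhex-5-en-3-yl]-5-methylphenol
Product: 7 (3R)-3-(2-methoxy-4-methylphenyl)-2-methylhex-5-en-3-ol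
Conditions: MeI, K2CO3, acetone, 50 °C
Reagents that add atoms: iodomethane CI
Why: Williamson ether synthesis in which only the phenol is deprotonated by K2CO3, so the tertiary alcohol should stay free.

Step 4
Reactants: 7 (3R)-3-(2-methoxy-4-methylphenyl)-2-methylhex-5-en-3-ol
Product: 8 triethyl{[(3R)-3-(2-methoxy-4-methylphenyl)-2-methylhex-5-en-3-yl]oxy}silane
Conditions: Et3SiOTf, 2,6-lutidine, CH2Cl2, −78 → 0 °C
Reagents that add atoms: triethylsilyl trifluoromethanesulfonate CC[Si](CC)(CC)OS(=O)(=O)C(F)(F)F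
Why: Silylation of a hindered tertiary alcohol with a silyl triflate and a hindered pyridine base masks O4 against O–H insertion of the later carbenoid.

Step 5
Reactants: 8 triethyl{[(3R)-3-(2-methoxy-4-methylphenyl)-2-methylhex-5-en-3-yl]oxy}silane
Product: 9 (3R)-3-(2-methoxy-4-methylphenyl)-4-methyl-3-[(triethylsilyl)oxy]pentanal
Conditions: OsO4 (2 mol %), NaIO4, 2,6-lutidine, dioxane/H2O 3:1, 25 °C
Reagents that add atoms: osmium tetroxide O=[Os](=O)(=O)=O (catalytic oxygen carrier); sodium periodate [Na+].[O-]I(=O)(=O)=O (terminal oxygen source)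
Why: Lemieux–Johnson cleavage (dihydroxylation, then periodate glycol cleavage) of the terminal alkene under lutidine buffering should leave the electron-rich arene and the silyl ether untouched.

Step 6
Reactants: 9 (3R)-3-(2-methoxy-4-methylphenyl)-4-methyl-3-[(triethylsilyl)oxy]pentanal
Product: 10 (3R)-3-(2-methoxy-4-methylphenyl)-4-methyl-3-[(triethylsilyl)oxy]pentanoic acid
Conditions: NaClO2, NaH2PO4, 2-methylbut-2-ene, t-BuOH/H2O, 0 → 25 °C
Reagents that add atoms: sodium chlorite [Na+].[O-]Cl=O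
Why: Pinnick oxidation of the aldehyde, with 2-methylbut-2-ene trapping hypochlorous acid so that the electron-rich arene is not chlorinated.

Step 7
Reactants: 10 (3R)-3-(2-methoxy-4-methylphenyl)-4-methyl-3-[(triethylsilyl)oxy]pentanoic acid
Product: 12 (5R)-2-diazo-5-(2-methoxy-4-methylphenyl)-6-methyl-5-[(triethylsilyl)oxy]heptan-3-one, via acid chloride 11 (not isolated)
Conditions: Me2C=C(Cl)NMe2, CH2Cl2, 0 °C; then MeCHN2 (3 equiv), Et2O, −20 → 0 °C
Reagents that add atoms: diazoethane CC=[N+]=[N-]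
Why: The α-chloroenamine makes the acid chloride without free HCl that could ionise the benzylic silyl ether, and acylation of diazoethane (Arndt–Eistert-type acylation of a diazoalkane, the excess taking up HCl) should give the α-methyl diazoketone.

Step 8
Reactants: 12 (5R)-2-diazo-5-(2-methoxy-4-methylphenyl)-6-methyl-5-[(triethylsilyl)oxy]heptan-3-one
Product: 14 (3R,8aR)-4-methoxy-6,8a-dimethyl-3-(propan-2-yl)-3-[(triethylsilyl)oxy]-3,8a-dihydroazulen-1(2H)-one, via norcaradiene 13 (not isolated)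
Conditions: Rh2(O2CCMe3)4 (1 mol %), CH2Cl2, 0 °C, slow addition of 12
Reagents that add atoms: none
Why: Rh2(O2CCMe3)4 takes N2 from 12 and the electrophilic rhodium carbenoid at C1 adds across the arene bond between the ipso carbon C5 and the unsubstituted ortho carbon C10 to give norcaradiene 13, whose thermally allowed disrotatory 6π electrocyclic opening breaks C5–C10 and leaves cycloheptatriene 14. The closest known reaction is the intramolecular Buchner reaction of 1-diazo-4-arylbutan-2-ones, which is established for α-methyl diazoketones (angular methyl) and for fully substituted benzylic carbons. The cyclopentanone ring closes by C1–C5 bond formation in the [2+1] addition (five-membered, exo with respect to the tether C2–C3–C4), and the seven-membered ring arises by one-carbon enlargement of the benzene ring (C1–C10 made, C5–C10 broken). C1, the only new stereocenter, is set by C4: the tether carbon C3 must stand over the arene face to reach C5–C10, and of the other two C4 substituents only the silyloxy oxygen, not isopropyl, can lie in the ring plane beside the ortho methoxy group, so isopropyl points to the far face and ends trans to the angular methyl (O4 cis to C1–CH3). The step needs regioselectivity for C5–C10 over the methoxy-bearing C5–C6 bond, which the C6 substituent should secure, and chemoselectivity over 1,2-hydride shift of the α-methyl carbenoid, insertion into the isopropyl C–H bond and ylide formation at O4, for which the electron-rich arene, the quaternary benzylic carbon holding the carbenoid over the ring, the hindered silyl ether, the bulky carboxylate ligand, low temperature and slow addition are relied on.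

Step 9
Reactants: 14 (3R,8aR)-4-methoxy-6,8a-dimethyl-3-(propan-2-yl)-3-[(triethylsilyl)oxy]-3,8a-dihydroazulen-1(2H)-one
Product: 15 (1S,3R,8aR)-4-methoxy-6,8a-dimethyl-3-(propan-2-yl)-3-[(triethylsilyl)oxy]-1,2,3,8a-tetrahydroazulen-1-ol
Conditions: (R)-2-methyl-CBS-oxazaborolidine [(3aR)-1-methyl-3,3-diphenyltetrahydro-1H,3H-pyrrolo[1,2-c][1,3,2]oxazaborole] (0.5 equiv), catecholborane, toluene, −40 °C
Reagents that add atoms: none
Why: Corey–Bakshi–Shibata reduction, in which the (R)-oxazaborolidine binds the carbonyl oxygen anti to the quaternary C1 and delivers hydride to the C2 face on the side of the angular methyl, should give the alcohol trans to C1–CH3 (S at C2) under reagent control, and the non-acidic medium spares the enol ether and the silyl ether.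

Step 10
Reactants: 15 (1S,3R,8aR)-4-methoxy-6,8a-dimethyl-3-(propan-2-yl)-3-[(triethylsilyl)oxy]-1,2,3,8a-tetrahydroazulen-1-ol
Product: 16 (1S,3R,8aR)-4-methoxy-6,8a-dimethyl-3-(propan-2-yl)-3-[(triethylsilyl)oxy]-1,2,3,8a-tetrahydroazulen-1-yl acetate
Conditions: Ac2O, Et3N, 4-(dimethylamino)pyridine (cat.), CH2Cl2, 25 °C
Reagents that add atoms: acetic anhydride CC(=O)OC(C)=O
Why: Acylation of the only free hydroxyl under nucleophilic catalysis by 4-(dimethylamino)pyridine.

Step 11
Reactants: 16 (1S,3R,8aR)-4-methoxy-6,8a-dimethyl-3-(propan-2-yl)-3-[(triethylsilyl)oxy]-1,2,3,8a-tetrahydroazulen-1-yl acetate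
Product: 18 (1S,3R,3aR,8aR)-3-hydroxy-6,8a-dimethyl-4-oxo-3-(propan-2-yl)-1,2,3,3a,4,8a-hexahydroazulen-1-yl acetate, via silylated dienone 17 (not isolated)
Conditions: 48 % aq. HF, MeCN, 0 → 25 °C
Reagents that add atoms: water O
Why: Acid hydrolysis of the dienyl methyl enol ether (protonation at C5, collapse of the hemiketal) together with fluoride-assisted cleavage of the silyl ether; C5 can equilibrate through the enol, and the trans-fused epimer should be favoured because the C6 carbonyl then lies cis to O4–H (hydrogen bond) and anti to isopropyl.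

Step 12
Reactants: 18 (1S,3R,3aR,8aR)-3-hydroxy-6,8a-dimethyl-4-oxo-3-(propan-2-yl)-1,2,3,3a,4,8a-hexahydroazulen-1-yl acetate
Product: 19 (1S,3R,3aR,8aR)-3-hydroxy-6,8a-dimethyl-4-oxo-3-(propan-2-yl)-1,2,3,3a,4,5,8,8a-octahydroazulen-1-yl acetate
Conditions: (η6-naphthalene)Cr(CO)3 (20 mol %), H2 (50 atm), THF, 25 °C
Reagents that add atoms: none
Why: Chromium tricarbonyl-catalysed 1,4-hydrogenation of a cisoid 1,3-diene: zerovalent chromium binds the ring-locked s-cis diene C7=C8–C9=C10 as an η4 ligand and adds H2 to its termini C7 and C10, leaving the C8=C9 alkene (the outcome known for dienoates such as sorbates), while the s-trans enone unit, the ester and the isolated product alkene should not be reduced.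

Step 13
Reactants: 19 (1S,3R,3aR,8aR)-3-hydroxy-6,8a-dimethyl-4-oxo-3-(propan-2-yl)-1,2,3,3a,4,5,8,8a-octahydroazulen-1-yl acetate
Product: 20 (1S,3R,3aS,4S,8aR)-3,4-dihydroxy-6,8a-dimethyl-3-(propan-2-yl)-1,2,3,3a,4,5,8,8a-octahydroazulen-1-yl acetate
Conditions: Me4N[BH(OAc)3], MeCN/AcOH 1:1, −30 °C
Reagents that add atoms: none
Why: Evans–Saksena hydroxyl-directed reduction, in which O4–H exchanges onto boron and hydride is delivered intramolecularly to the face of the C6 carbonyl turned toward O4, should place the new C6–O bond cis to H5 (S at C6), and at −30 °C the β,γ-enone should not move into conjugation.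

Step 14
Reactants: 20 (1S,3R,3aS,4S,8aR)-3,4-dihydroxy-6,8a-dimethyl-3-(propan-2-yl)-1,2,3,3a,4,5,8,8a-octahydroazulen-1-yl acetate; 21 4-methoxybenzoyl chloride
Product: 22 (1S,3R,3aS,4S,8aR)-1-(acetyloxy)-3-hydroxy-6,8a-dimethyl-3-(propan-2-yl)-1,2,3,3a,4,5,8,8a-octahydroazulen-4-yl 4-methoxybenzoate
Conditions: 21, 4-(dimethylamino)pyridine, Et3N, CH2Cl2, 25 → 40 °C
Reagents that add atoms: none
Why: Acylation of the secondary C6 alcohol by the aroyl chloride under nucleophilic catalysis, the tertiary O4–H being too hindered to react.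

**Compound list**

1 | 3-methylphenol | Cc1cccc(O)c1 | starting material
2 | 2-methylpropanoyl chloride | CC(C)C(Cl)=O | starting material
3 | 3-methylphenyl 2-methylpropanoate | CC(C)C(=O)Oc1cccc(C)c1 | intermediate (not isolated)
4 | 1-(2-hydroxy-4-methylphenyl)-2-methylpropan-1-one | CC(C)C(=O)c1ccc(C)cc1O | intermediate
5 | (3aS,7aS)-2-allyl-1,3-bis(4-bromobenzyl)-2-chlorooctahydro-1H-1,3,2-benzodiazasilole | C=CC[Si]1(Cl)N(Cc2ccc(Br)cc2)[C@H]2CCCC[C@@H]2N1Cc1ccc(Br)cc1 | starting material
6 | 2-[(3R)-3-hydroxy-2-methylhex-5-en-3-yl]-5-methylphenol | C=CC[C@@](O)(C(C)C)c1ccc(C)cc1O | intermediate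
7 | (3R)-3-(2-methoxy-4-methylphenyl)-2-methylhex-5-en-3-ol | C=CC[C@@](O)(C(C)C)c1ccc(C)cc1OC | intermediate
8 | triethyl{[(3R)-3-(2-methoxy-4-methylphenyl)-2-methylhex-5-en-3-yl]oxy}silane | C=CC[C@@](O[Si](CC)(CC)CC)(C(C)C)c1ccc(C)cc1OC | intermediate
9 | (3R)-3-(2-methoxy-4-methylphenyl)-4-methyl-3-[(triethylsilyl)oxy]pentanal | O=CC[C@@](O[Si](CC)(CC)CC)(C(C)C)c1ccc(C)cc1OC | intermediate
10 | (3R)-3-(2-methoxy-4-methylphenyl)-4-methyl-3-[(triethylsilyl)oxy]pentanoic acid | OC(=O)C[C@@](O[Si](CC)(CC)CC)(C(C)C)c1ccc(C)cc1OC | intermediate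
11 | (3R)-3-(2-methoxy-4-methylphenyl)-4-methyl-3-[(triethylsilyl)oxy]pentanoyl chloride | ClC(=O)C[C@@](O[Si](CC)(CC)CC)(C(C)C)c1ccc(C)cc1OC | intermediate (not isolated)
12 | (5R)-2-diazo-5-(2-methoxy-4-methylphenyl)-6-methyl-5-[(triethylsilyl)oxy]heptan-3-one | CC(=[N+]=[N-])C(=O)C[C@@](O[Si](CC)(CC)CC)(C(C)C)c1ccc(C)cc1OC | intermediate (key-step precursor)
13 | norcaradiene valence tautomer of 14 (cyclopropane C1–C5–C10 fused to the cyclopentanone and to a 2-methoxy-4-methylcyclohexadiene) | COC1=CC(C)=C[C@@H]2[C@@]3(C)C(=O)C[C@@](O[Si](CC)(CC)CC)(C(C)C)[C@@]123 | intermediate (not isolated)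
14 | (3R,8aR)-4-methoxy-6,8a-dimethyl-3-(propan-2-yl)-3-[(triethylsilyl)oxy]-3,8a-dihydroazulen-1(2H)-one | COC1=C2[C@](O[Si](CC)(CC)CC)(C(C)C)CC(=O)[C@]2(C)C=CC(C)=C1 | intermediate (key-step product)
15 | (1S,3R,8aR)-4-methoxy-6,8a-dimethyl-3-(propan-2-yl)-3-[(triethylsilyl)oxy]-1,2,3,8a-tetrahydroazulen-1-ol | COC1=C2[C@](O[Si](CC)(CC)CC)(C(C)C)C[C@H](O)[C@]2(C)C=CC(C)=C1 | intermediate
16 | (1S,3R,8aR)-4-methoxy-6,8a-dimethyl-3-(propan-2-yl)-3-[(triethylsilyl)oxy]-1,2,3,8a-tetrahydroazulen-1-yl acetate | COC1=C2[C@](O[Si](CC)(CC)CC)(C(C)C)C[C@H](OC(C)=O)[C@]2(C)C=CC(C)=C1 | intermediate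
17 | (1S,3R,3aR,8aR)-6,8a-dimethyl-4-oxo-3-(propan-2-yl)-3-[(triethylsilyl)oxy]-1,2,3,3a,4,8a-hexahydroazulen-1-yl acetate | O=C1C=C(C)C=C[C@@]2(C)[C@@H](OC(C)=O)C[C@@](O[Si](CC)(CC)CC)(C(C)C)[C@H]12 | intermediate (not isolated)
18 | (1S,3R,3aR,8aR)-3-hydroxy-6,8a-dimethyl-4-oxo-3-(propan-2-yl)-1,2,3,3a,4,8a-hexahydroazulen-1-yl acetate | O=C1C=C(C)C=C[C@@]2(C)[C@@H](OC(C)=O)C[C@@](O)(C(C)C)[C@H]12 | intermediate
19 | (1S,3R,3aR,8aR)-3-hydroxy-6,8a-dimethyl-4-oxo-3-(propan-2-yl)-1,2,3,3a,4,5,8,8a-octahydroazulen-1-yl acetate | O=C1CC(C)=CC[C@@]2(C)[C@@H](OC(C)=O)C[C@@](O)(C(C)C)[C@H]12 | intermediate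
20 | (1S,3R,3aS,4S,8aR)-3,4-dihydroxy-6,8a-dimethyl-3-(propan-2-yl)-1,2,3,3a,4,5,8,8a-octahydroazulen-1-yl acetate | O[C@H]1CC(C)=CC[C@@]2(C)[C@@H](OC(C)=O)C[C@@](O)(C(C)C)[C@H]12 | intermediate
21 | 4-methoxybenzoyl chloride | COc1ccc(C(Cl)=O)cc1 | starting material
22 | (1S,3R,3aS,4S,8aR)-1-(acetyloxy)-3-hydroxy-6,8a-dimethyl-3-(propan-2-yl)-1,2,3,3a,4,5,8,8a-octahydroazulen-4-yl 4-methoxybenzoate | COc1ccc(C(=O)O[C@H]2CC(C)=CC[C@@]3(C)[C@@H](OC(C)=O)C[C@@](O)(C(C)C)[C@H]23)cc1 | target

**Step count and risks**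

Total step count: 14. Longest linear sequence: 14 steps (1 to 22).

Step 8. What may go wrong: facial discrimination may be poor because the C4–aryl bond rotates freely, and the carbenoid may be diverted (1,2-hydride shift, C–H insertion at isopropyl, ylide formation at O4) if the reactive conformer is thinly populated. The fallback sets out from 6 and comes back at 18. t-Bu2Si(OTf)2 with 2,6-lutidine should tie the phenol oxygen and O4 into a six-membered ring, giving silylene acetal F1. The operations of steps 5 to 7 then lead through aldehyde F2 and acid F3 to diazoketone F4. In F4 the ring holds O4 in the arene plane beside the aryl oxygen, so C3 and isopropyl can only stand on opposite faces and the carbenoid can only meet C5–C10 from the face that puts O4 cis to the angular methyl. Dirhodium-catalysed closure should give bridged azulenone F5, a cyclic silyl enol ether. Oxazaborolidine reduction to alcohol F6 and acetylation to acetate F7 follow steps 9 and 10. Aqueous HF in MeCN then cleaves both Si–O bonds, protonates C5 and delivers 18.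

Step 12. What may go wrong: hydrogen transfer may stall at the diene terminus next to the quaternary carbon, or the β,γ-enone may drift into conjugation on the metal. The fallback sets out from 15 and comes back at 22, with a dissolving-metal reduction on an ester-free relative. i-Pr3SiOTf with 2,6-lutidine should give bis-silyl ether F8. Aqueous HF in MeCN at 0 °C hydrolyses the enol ether and removes the tertiary triethylsilyl group while the triisopropylsilyl ether stays, giving dienone F9. Li in NH3/THF with t-BuOH (1 equiv) at −78 °C, quenched with solid NH4Cl, effects 1,6-reduction of the linear dienone with kinetic α-protonation of the dienolate and gives β,γ-enone F10. Me4N[BH(OAc)3] then gives diol F11, acylation with 21 gives ester F12, HF·pyridine gives alcohol F13, and Ac2O with 4-(dimethylamino)pyridine gives 22.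

Step 9. What may go wrong: reagent control may be overridden by the substrate, hydride entering anti to the angular methyl and the silyloxy group. The fallback sets out from 14 and comes back at 18, with internal hydride delivery in place of an external reagent. Aqueous HF in MeCN gives hydroxy dione F14. Me4N[BH(OAc)3] in MeCN/AcOH reduces both carbonyl groups by delivery from O4–H, giving triol F15 with the C2 and C6 oxygens both on the face opposite O4. MnO2 in CH2Cl2 re-oxidises only the dienylic C6 alcohol, giving dienone diol F16, and Ac2O with 4-(dimethylamino)pyridine acetylates the C2 hydroxyl to give 18.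

**Further compounds**

F1 | step 8 | (4R)-2,2-di-tert-butyl-7-methyl-4-(propan-2-yl)-4-(prop-2-en-1-yl)-4H-1,3,2-benzodioxasiline | C=CC[C@]1(C(C)C)O[Si](C(C)(C)C)(C(C)(C)C)Oc2cc(C)ccc21
F2 | step 8 | [(4R)-2,2-di-tert-butyl-7-methyl-4-(propan-2-yl)-4H-1,3,2-benzodioxasilin-4-yl]acetaldehyde | O=CC[C@]1(C(C)C)O[Si](C(C)(C)C)(C(C)(C)C)Oc2cc(C)ccc21
F3 | step 8 | [(4R)-2,2-di-tert-butyl-7-methyl-4-(propan-2-yl)-4H-1,3,2-benzodioxasilin-4-yl]acetic acid | OC(=O)C[C@]1(C(C)C)O[Si](C(C)(C)C)(C(C)(C)C)Oc2cc(C)ccc21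
F4 | step 8 | 3-diazo-1-[(4R)-2,2-di-tert-butyl-7-methyl-4-(propan-2-yl)-4H-1,3,2-benzodioxasilin-4-yl]butan-2-one | CC(=[N+]=[N-])C(=O)C[C@]1(C(C)C)O[Si](C(C)(C)C)(C(C)(C)C)Oc2cc(C)ccc21
F5 | step 8 | analogue of 14 in which O4 and the C6 enol oxygen are joined by Si(t-Bu)2 (same configuration at C1 and C4) | CC1=CC2=C3[C@@](C(C)C)(O[Si](C(C)(C)C)(C(C)(C)C)O2)CC(=O)[C@]3(C)C=C1
F6 | step 8 | C2 alcohol of F5 (hydroxyl trans to the C1 methyl) | CC1=CC2=C3[C@@](C(C)C)(O[Si](C(C)(C)C)(C(C)(C)C)O2)C[C@H](O)[C@]3(C)C=C1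
F7 | step 8 | C2 acetate of F6 | CC1=CC2=C3[C@@](C(C)C)(O[Si](C(C)(C)C)(C(C)(C)C)O2)C[C@H](OC(C)=O)[C@]3(C)C=C1
F8 | step 12 | C2 triisopropylsilyl ether of 15 | COC1=C2[C@](O[Si](CC)(CC)CC)(C(C)C)C[C@H](O[Si](C(C)C)(C(C)C)C(C)C)[C@]2(C)C=CC(C)=C1
F9 | step 12 | analogue of 18 with OSi(i-Pr)3 in place of OAc at C2 | O=C1C=C(C)C=C[C@@]2(C)[C@@H](O[Si](C(C)C)(C(C)C)C(C)C)C[C@@](O)(C(C)C)[C@H]12
F10 | step 12 | analogue of 19 with OSi(i-Pr)3 in place of OAc at C2 | O=C1CC(C)=CC[C@@]2(C)[C@@H](O[Si](C(C)C)(C(C)C)C(C)C)C[C@@](O)(C(C)C)[C@H]12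
F11 | step 12 | analogue of 20 with OSi(i-Pr)3 in place of OAc at C2 | O[C@H]1CC(C)=CC[C@@]2(C)[C@@H](O[Si](C(C)C)(C(C)C)C(C)C)C[C@@](O)(C(C)C)[C@H]12
F12 | step 12 | analogue of 22 with OSi(i-Pr)3 in place of OAc at C2 | COc1ccc(C(=O)O[C@H]2CC(C)=CC[C@@]3(C)[C@@H](O[Si](C(C)C)(C(C)C)C(C)C)C[C@@](O)(C(C)C)[C@H]23)cc1
F13 | step 12 | (1S,3R,3aS,4S,8aR)-1,3-dihydroxy-6,8a-dimethyl-3-(propan-2-yl)-1,2,3,3a,4,5,8,8a-octahydroazulen-4-yl 4-methoxybenzoate | COc1ccc(C(=O)O[C@H]2CC(C)=CC[C@@]3(C)[C@@H](O)C[C@@](O)(C(C)C)[C@H]23)cc1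
F14 | step 9 | (3R,3aR,8aR)-3-hydroxy-6,8a-dimethyl-3-(propan-2-yl)-3,3a-dihydroazulene-1,4(2H,8aH)-dione | O=C1C=C(C)C=C[C@@]2(C)C(=O)C[C@@](O)(C(C)C)[C@H]12
F15 | step 9 | (1S,3R,3aS,4S,8aR)-6,8a-dimethyl-3-(propan-2-yl)-1,2,3,3a,4,8a-hexahydroazulene-1,3,4-triol | O[C@H]1C=C(C)C=C[C@@]2(C)[C@@H](O)C[C@@](O)(C(C)C)[C@H]12
F16 | step 9 | (1S,3R,3aR,8aR)-1,3-dihydroxy-6,8a-dimethyl-3-(propan-2-yl)-1,2,3,3a-tetrahydroazulen-4(8aH)-one | O=C1C=C(C)C=C[C@@]2(C)[C@@H](O)C[C@@](O)(C(C)C)[C@H]12
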